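**Retrosynthetic overview**

1. The two methyl ethers are cut first (O-methylation of a 2,5-dihydroxy-3,6-bis(indolyl)-1,4-benzoquinone), and the C2 hydroxyl is traced back to a vinylogous acid chloride (C2–Cl).
2. Key disconnection: the bond from quinone C6 to C3' of the unsubstituted indole. It is made by a [3,3] shift of an N1'–O–C5 ether, assembled in the same flask from 1-hydroxyindole and the C5–Cl of a 2,5-dichloro-3-(indol-3-yl)quinone. The N1'–O bond is a temporary tether, absent from the target, and is cleaved as the C–C bond forms.
3. Enabling feature: the oxygen-bearing ring carbon C5 sits directly beside C6, the carbon that must carry the indol-3-yl group. O–C5=C6 of the quinone and N1'–C2'=C3' of the pyrrole ring can therefore be linked through N–O into the six-atom array C3'=C2'–N1'–O–C5=C6. Both carbon termini are nucleophilic in character; the weak N–O bond is the internal oxidant that joins them, and its oxygen stays on C5 as the future methoxy oxygen.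
4. The other quinone–indole bond (at C3) comes from acid-promoted conjugate addition of 2-(2-methylbut-3-en-2-yl)indole to 2,5-dichloro-1,4-benzoquinone, then reoxidation.
5. Ring formation: only the pyrrole ring of the 2-substituted indole is built (Madelung closure of an N-(o-tolyl)amide). The quinone ring and the second indole nucleus (as indoline) are bought.

Key step: step 5

Remark: quinone locants used throughout are C1 and C4 (carbonyls), C2 and C5 (chlorine or oxygen), C3 (2-substituted indol-3-yl) and C6 (site of the second indole), with primed locants for that second indole; the target has no stereocentre; 1-hydroxyindole is assumed to be usable only as a freshly made cold solution, because it decomposes on concentration.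

**Route**

Step 1
Reactants: 1 2,2-dimethylbut-3-enoic acid; 2 2-methylaniline (o-toluidine)
Product: 4 N-(2-methylphenyl)-2,2-dimethylbut-3-enamide, via 2,2-dimethylbut-3-enoyl chloride 3 (not isolated)
Conditions: (COCl)2, DMF (cat.), CH2Cl2, 0 → 23 °C; then 2, Et3N, CH2Cl2, 0 → 23 °C
Reagents that add atoms: oxalyl chloride, ClC(=O)C(=O)Cl (gives the chlorine of intermediate 3; no atom of it stays in 4)
Why: Acid chloride formation followed by Schotten–Baumann-type N-acylation should be clean because the α-quaternary acid cannot form a ketene and the aniline nitrogen is the only nucleophile.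

Step 2
Reactants: 4 N-(2-methylphenyl)-2,2-dimethylbut-3-enamide
Product: 5 2-(2-methylbut-3-en-2-yl)-1H-indole
Conditions: n-BuLi (3 equiv), THF, −20 → 23 °C; aq NH4Cl
Reagents that add atoms: none
Why: Madelung indole synthesis in its organolithium variant, in which N- and benzylic C-lithiation, attack of the benzylic anion on the amidate carbon and loss of lithium oxide close the pyrrole ring, and the tertiary non-enolisable acyl group (as in the corresponding pivalamide case) excludes α-deprotonation.

Step 3
Reactants: 5 2-(2-methylbut-3-en-2-yl)-1H-indole; 6 2,5-dichloro-1,4-benzoquinone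
Product: 8 2,5-dichloro-3-[2-(2-methylbut-3-en-2-yl)-1H-indol-3-yl]cyclohexa-2,5-diene-1,4-dione, via 2,5-dichloro-3-(indol-3-yl)hydroquinone 7 (not isolated)
Conditions: conc. HCl (cat.), THF, 23 °C; then DDQ (1.1 equiv), 23 °C
Reagents that add atoms: none
Why: Acid-promoted conjugate (Friedel–Crafts type) addition of indole C3 to a C–H position of the activated dichloroquinone followed by DDQ dehydrogenation of the hydroquinone is the established way to join 2-substituted indoles to 2,5-dichlorobenzoquinone, and the hindered, deactivated mono-adduct should not take up a second bulky indole.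

Step 4
Reactants: 9 indoline (2,3-dihydro-1H-indole)
Product: 10 1-hydroxyindole (1H-indol-1-ol), kept as a solution
Conditions: Na2WO4·2H2O (0.2 equiv), 30% aq H2O2 (10 equiv), MeOH/H2O, 0 → 20 °C; extraction into Et2O, exchange to MeCN below 20 °C, used at once
Reagents that add atoms: hydrogen peroxide, OO
Why: Tungstate-catalysed peroxide oxidation of an indoline is a known route to 1-hydroxyindoles, running through the N-hydroxyindoline and the cyclic nitrone, which tautomerises to the aromatic N-hydroxyindole.

Step 5
Reactants: 8 2,5-dichloro-3-[2-(2-methylbut-3-en-2-yl)-1H-indol-3-yl]cyclohexa-2,5-diene-1,4-dione; 10 1-hydroxyindole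
Product: 13 2-chloro-5-hydroxy-6-(1H-indol-3-yl)-3-[2-(2-methylbut-3-en-2-yl)-1H-indol-3-yl]cyclohexa-2,5-diene-1,4-dione, via N-(quinon-5-yloxy)indole 11 (not isolated), via 3H-indole cyclohexenetrione 12 (not isolated)
Conditions: 10 (1.3 equiv, MeCN solution), K2CO3 (2.5 equiv), MeCN, 0 → 40 °C, dark, Ar; then 1 M HCl
Reagents that add atoms: none
Why: Proposed new method: the oxyanion of 10 should displace the less hindered chloride at C5 of 8 by addition–elimination (C5 is a vinylogous acid chloride carbon, β to the C1 carbonyl), giving ether 11, in which C3'=C2'–N1'–O–C5=C6 is a 1,5-diene equivalent; a [3,3] sigmatropic shift then breaks the weak N1'–O bond, forms the C6–C3' bond and turns C5–O into a carbonyl (12), and two proton shifts (3H-indole to 1H-indole, C6–H of the 1,3-dicarbonyl to the enol) should deliver hydroxyquinone 13 as its potassium salt. The closest known reaction types are the [3,3] rearrangements of N-aryloxyindoles and N-alkenyloxyindoles, which give 3-(2-hydroxyaryl)indoles and indol-3-yl carbonyl compounds, and the ipso substitution of haloquinones by aryloxides; new here is a quinone enol carbon as the migration terminus. No ring is closed and no stereocentre survives, because the two stereocentres of 12 are erased by the tautomerisations. Three selectivities are needed: attack at C5–Cl and not C2–Cl, secured by the twisted 2-tert-alkylindolyl group at C3 that shields C2; O-attack and not C-attack of the 1-oxyindole anion, expected for its hard α-effect oxygen; and bonding at C3' and not at a benzo carbon, secured because the pyrrole C2'=C3' bond is the only π bond that reaches C6 without loss of benzenoid aromaticity. The step joins two carbons of like (nucleophilic) polarity, indole C3' and the α-carbon of a vinylogous ester, which is possible only because the N–O tether acts as built-in oxidant, so the quinone oxidation level is kept without an external oxidant.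

Step 6
Reactants: 13 2-chloro-5-hydroxy-6-(1H-indol-3-yl)-3-[2-(2-methylbut-3-en-2-yl)-1H-indol-3-yl]cyclohexa-2,5-diene-1,4-dione
Product: 14 2,5-dihydroxy-6-(1H-indol-3-yl)-3-[2-(2-methylbut-3-en-2-yl)-1H-indol-3-yl]cyclohexa-2,5-diene-1,4-dione
Conditions: 2 M aq NaOH, MeOH, 65 °C, N2; then 1 M HCl to pH 2
Reagents that add atoms: sodium hydroxide, [Na+].[OH-]
Why: Addition–elimination of hydroxide at the remaining vinylogous acid chloride carbon C2 is the standard conversion of chlorinated bis(indolyl)quinones into the dihydroxyquinones, and the indole rings and the terminal alkene should tolerate the base.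

Step 7
Reactants: 14 2,5-dihydroxy-6-(1H-indol-3-yl)-3-[2-(2-methylbut-3-en-2-yl)-1H-indol-3-yl]cyclohexa-2,5-diene-1,4-dione
Product: 15 2,5-dimethoxy-6-(1H-indol-3-yl)-3-[2-(2-methylbut-3-en-2-yl)-1H-indol-3-yl]cyclohexa-2,5-diene-1,4-dione (target)
Conditions: TMSCHN2 (2 M in hexanes, 3 equiv), PhMe/MeOH 4:1, 0 → 23 °C
Reagents that add atoms: trimethylsilyldiazomethane, C[Si](C)(C)C=[N+]=[N-] (supplies the carbon of each O-methyl group)
Why: Diazomethane released from TMSCHN2 in methanol should O-methylate the strongly acidic vinylogous carboxylic acid hydroxyls, while the far less acidic indole N–H groups and the fully substituted quinone double bonds stay untouched.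

**Compound list**

1 | 2,2-dimethylbut-3-enoic acid | C=CC(C)(C)C(=O)O | starting material
2 | 2-methylaniline (o-toluidine) | Cc1ccccc1N | starting material
3 | 2,2-dimethylbut-3-enoyl chloride (not isolated) | C=CC(C)(C)C(=O)Cl | intermediate
4 | N-(2-methylphenyl)-2,2-dimethylbut-3-enamide | C=CC(C)(C)C(=O)Nc1ccccc1C | intermediate
5 | 2-(2-methylbut-3-en-2-yl)-1H-indole | C=CC(C)(C)c1cc2ccccc2[nH]1 | intermediate
6 | 2,5-dichloro-1,4-benzoquinone | O=C1C=C(Cl)C(=O)C=C1Cl | starting material
7 | 2,5-dichloro-3-[2-(2-methylbut-3-en-2-yl)-1H-indol-3-yl]benzene-1,4-diol (not isolated) | C=CC(C)(C)c1[nH]c2ccccc2c1-c1c(O)c(Cl)cc(O)c1Cl | intermediate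
8 | 2,5-dichloro-3-[2-(2-methylbut-3-en-2-yl)-1H-indol-3-yl]cyclohexa-2,5-diene-1,4-dione | C=CC(C)(C)c1[nH]c2ccccc2c1C1=C(Cl)C(=O)C=C(Cl)C1=O | intermediate
9 | indoline (2,3-dihydro-1H-indole) | C1Cc2ccccc2N1 | starting material
10 | 1-hydroxyindole (1H-indol-1-ol), handled in solution | On1ccc2ccccc21 | intermediate
11 | 2-chloro-5-(1H-indol-1-yloxy)-3-[2-(2-methylbut-3-en-2-yl)-1H-indol-3-yl]cyclohexa-2,5-diene-1,4-dione (not isolated) | C=CC(C)(C)c1[nH]c2ccccc2c1C1=C(Cl)C(=O)C=C(On2ccc3ccccc32)C1=O | intermediate
12 | 5-chloro-3-(3H-indol-3-yl)-6-[2-(2-methylbut-3-en-2-yl)-1H-indol-3-yl]cyclohex-5-ene-1,2,4-trione (not isolated; two transient stereocentres, unassigned mixture) | C=CC(C)(C)c1[nH]c2ccccc2c1C1=C(Cl)C(=O)C(C2C=Nc3ccccc32)C(=O)C1=O | intermediate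
13 | 2-chloro-5-hydroxy-6-(1H-indol-3-yl)-3-[2-(2-methylbut-3-en-2-yl)-1H-indol-3-yl]cyclohexa-2,5-diene-1,4-dione | C=CC(C)(C)c1[nH]c2ccccc2c1C1=C(Cl)C(=O)C(c2c[nH]c3ccccc23)=C(O)C1=O | intermediate
14 | 2,5-dihydroxy-6-(1H-indol-3-yl)-3-[2-(2-methylbut-3-en-2-yl)-1H-indol-3-yl]cyclohexa-2,5-diene-1,4-dione | C=CC(C)(C)c1[nH]c2ccccc2c1C1=C(O)C(=O)C(c2c[nH]c3ccccc23)=C(O)C1=O | intermediate
15 | 2,5-dimethoxy-6-(1H-indol-3-yl)-3-[2-(2-methylbut-3-en-2-yl)-1H-indol-3-yl]cyclohexa-2,5-diene-1,4-dione | C=CC(C)(C)c1[nH]c2ccccc2c1C1=C(OC)C(=O)C(c2c[nH]c3ccccc23)=C(OC)C1=O | target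

**Step count**

Total steps: 7. Longest linear sequence: 6 steps (steps 1, 2, 3, 5, 6, 7); step 4 is a one-step side branch.

**Steps most likely to fail**

Step 5 (Proposed new method). What may go wrong: electron transfer from the electron-rich 1-oxyindole anion to the chloroquinone instead of substitution; addition at the C6–H position or at the C2 chloride, so that the ether is placed where the shift cannot end in an enol; or decay of 1-hydroxyindole before it is captured. Fallback, from 8 back to 14, by known polar chemistry: commercial indole (c1ccc2[nH]ccc2c1) is added to the free C6–H position of 8 under the conditions of step 3 (conc. HCl, THF, 23 °C). This should give 2,5-dichloro-3-(1H-indol-3-yl)-6-[2-(2-methylbut-3-en-2-yl)-1H-indol-3-yl]benzene-1,4-diol F1. DDQ then dehydrogenates it to 2,5-dichloro-3-(1H-indol-3-yl)-6-[2-(2-methylbut-3-en-2-yl)-1H-indol-3-yl]cyclohexa-2,5-diene-1,4-dione F2. NaOH in MeOH/H2O at reflux replaces both chlorides and reaches 14, after which step 7 follows. This is the established sequential addition of two different indoles to 2,5-dichlorobenzoquinone.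

Step 4. What may go wrong: over-oxidation, or dimerisation of the unsubstituted N-hydroxyindole during oxidation or solvent exchange, so that too little intact 10 reaches step 5. Fallback by reductive ring closure instead of oxidation: it does not branch from a route intermediate but replaces starting material 9 by commercial 2-nitrotoluene (Cc1ccccc1[N+](=O)[O-]), and it comes back at 10. Condensation with N,N-dimethylformamide dimethyl acetal (DMF, 110 °C; Leimgruber–Batcho enamine formation) should give (E)-N,N-dimethyl-2-(2-nitrophenyl)ethen-1-amine F3. Partial reduction with Zn and NH4Cl (aq EtOH/Et2O, 20 °C) stops at N-{2-[(E)-2-(dimethylamino)ethenyl]phenyl}hydroxylamine F4, which is not isolated. It cyclises with loss of dimethylamine to 10, which is carried into step 5 as a solution.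

Step 6. What may go wrong: slow displacement of the hindered C2 chloride on the anionic ring, and base-mediated degradation of the electron-rich bis(indolyl)quinone on prolonged heating. Fallback, from 13 back to 15, with the order of events reversed so that the displacement runs on a neutral, more electrophilic ring with methoxide: 13 is O-methylated with TMSCHN2 (PhMe/MeOH, 0 → 23 °C) to 2-chloro-5-methoxy-6-(1H-indol-3-yl)-3-[2-(2-methylbut-3-en-2-yl)-1H-indol-3-yl]cyclohexa-2,5-diene-1,4-dione F5. NaOMe in MeOH/THF at 0 °C then exchanges the chloride by addition–elimination and gives 15 directly; attack at the methoxy-bearing carbon is degenerate, so steps 6 and 7 are both replaced.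

**Further compounds**

F1 | step 5 | 2,5-dichloro-3-(1H-indol-3-yl)-6-[2-(2-methylbut-3-en-2-yl)-1H-indol-3-yl]benzene-1,4-diol | C=CC(C)(C)c1[nH]c2ccccc2c1-c1c(O)c(Cl)c(-c2c[nH]c3ccccc23)c(O)c1Cl
F2 | step 5 | 2,5-dichloro-3-(1H-indol-3-yl)-6-[2-(2-methylbut-3-en-2-yl)-1H-indol-3-yl]cyclohexa-2,5-diene-1,4-dione | C=CC(C)(C)c1[nH]c2ccccc2c1C1=C(Cl)C(=O)C(c2c[nH]c3ccccc23)=C(Cl)C1=O
F3 | step 4 | (E)-N,N-dimethyl-2-(2-nitrophenyl)ethen-1-amine | CN(C)/C=C/c1ccccc1[N+](=O)[O-]
F4 | step 4 | N-{2-[(E)-2-(dimethylamino)ethenyl]phenyl}hydroxylamine | CN(C)/C=C/c1ccccc1NO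
F5 | step 6 | 2-chloro-5-methoxy-6-(1H-indol-3-yl)-3-[2-(2-methylbut-3-en-2-yl)-1H-indol-3-yl]cyclohexa-2,5-diene-1,4-dione | C=CC(C)(C)c1[nH]c2ccccc2c1C1=C(Cl)C(=O)C(c2c[nH]c3ccccc23)=C(OC)C1=O
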